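**Plan**

1. Retrosynthetic cuts: first all benzyl-type O–C bonds and the C8–Br bond of the bottom unit. Then, in one event, C4(top)–C8(middle) and the C2–C3 bond of the top ring C, C2 returning to C4. The top unit thus becomes a 2-aryl-2,3-dihydrobenzofuran-3-carbaldehyde (five-membered ring O1–C2–C4–C4a–C8a, C3 outside it as CHO; flavan numbering kept).
2. Enabling feature: C4 of the top unit is benzylic to ring A and conjugated to O1, 5-O and 7-O, so a C4 cation is strongly stabilised. C2 (bonded to O1 and ring B) is an excellent migrating carbon, so its 1,2-shift from C4 to the formyl carbon expands the furan ring to ring C and leaves the C4 cation for the middle unit.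
3. Lower half: cut C4(middle)–C6(bottom); both units come from (−)-epicatechin. Iodine caps C8 of the electrophile (removed before the key step); bromine blocks C8 of the bottom unit (removed at the end).
4. Forward order: symmetric phloroglucinol tris-ether (three molecules of one benzyl chloride on one phloroglucinol core) → ketoester → diazoester → Rh C–H insertion (furan ring) → trans ester → alcohol → aldehyde. Separately: epicatechin → benzyl ether → 8-bromo unit and 8-iodo-4-alkoxy unit → 4β→6 dimer → deiodination. Then aldehyde + dimer → ring C and the 4β→8 bond; hydrogenolysis.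
5. Stereochemistry: the six centres of the lower units come from (−)-epicatechin; both 4β bonds arise by attack anti to the 3-oxygen. Top C2 comes from the chiral Rh catalyst and is retained in the shift (2S in the aldehyde = 2R in the flavan); top C3 from rotamer control of the shift; top C4 from anti attack.

Key step: step 14

Remark on the chemistry: the Rh2(PTTL)4 enantiomer is the one that induces the 2S configuration in step 4 on this 2,6-dialkoxyaryl diazoacetate. The (S)-auxiliary in the fallback to step 4 is assumed to induce the 2S configuration; if its sense is opposite, the (R)-auxiliary is used and nothing else changes.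

**Route**

Step 1
Reactants: 1 phloroglucinol triacetate; 2 3,4-bis(benzyloxy)benzyl chloride (3.3 equiv)
Product: 3 1,3,5-tris{[3,4-bis(benzyloxy)benzyl]oxy}benzene
Conditions: 2 (3.3 equiv), NaH (6.6 equiv), DMF, 0 °C; H2O (3 equiv) added slowly; rt
Reagents that add atoms: 3,4-bis(benzyloxy)benzyl chloride (compound 2: three molecules are taken up per molecule of 1), ClCc1ccc(OCc2ccccc2)c(OCc2ccccc2)c1
Why: Threefold Williamson etherification (1 + 3 × 2 + 6 NaH + 3 H2O → 3 + 3 NaOAc + 3 NaCl + 6 H2) with in situ acetate cleavage keeps the free phenoxide concentration low, so O-alkylation should outrun C-alkylation of the phloroglucinol core.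

Step 2
Reactants: 3 1,3,5-tris{[3,4-bis(benzyloxy)benzyl]oxy}benzene
Product: 4 methyl 2-oxo-2-(2,4,6-tris{[3,4-bis(benzyloxy)benzyl]oxy}phenyl)acetate
Conditions: methyl chlorooxoacetate (1.2 equiv), SnCl4 (1.2 equiv), CH2Cl2, −78 °C; aq. NaHCO3
Reagents that add atoms: methyl chlorooxoacetate, COC(=O)C(Cl)=O
Why: Friedel–Crafts acylation of a very electron-rich arene whose three free positions are equivalent, so a single ketoester should form, and the low temperature should spare the benzyl-type ethers.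

Step 3
Reactants: 4 methyl 2-oxo-2-(2,4,6-tris{[3,4-bis(benzyloxy)benzyl]oxy}phenyl)acetate
Product: 6 methyl 2-diazo-2-(2,4,6-tris{[3,4-bis(benzyloxy)benzyl]oxy}phenyl)acetate, via tosylhydrazone 5 (not isolated)
Conditions: TsNHNH2 (1.2 equiv), MeOH/THF, 60 °C; evaporate; DBU (1.5 equiv), CH2Cl2, rt
Reagents that add atoms: p-toluenesulfonyl hydrazide, NNS(=O)(=O)c1ccc(C)cc1
Why: Hydrazone condensation followed by base-induced loss of sulfinate (Bamford–Stevens type) is the standard conversion of aryl glyoxylates into aryl diazoacetates.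

Step 4
Reactants: 6 methyl 2-diazo-2-(2,4,6-tris{[3,4-bis(benzyloxy)benzyl]oxy}phenyl)acetate
Product: 7 methyl (2S,3R)-2-[3,4-bis(benzyloxy)phenyl]-4,6-bis{[3,4-bis(benzyloxy)benzyl]oxy}-2,3-dihydrobenzofuran-3-carboxylate (cis)
Conditions: Rh2(PTTL)4 (1 mol %; the antipode that furnishes 2S), toluene, −60 °C
Reagents that add atoms: none
Why: Enantioselective intramolecular 1,5 C–H insertion of the donor/acceptor rhodium carbene into an ortho O–CH2Ar bond should close the furan ring; the two ortho ethers are identical, so either gives 7, and the chiral carboxylate ligands set C2 (cis ester as the kinetic product).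

Step 5
Reactants: 7 cis ester
Product: 8 methyl (2S,3S)-2-[3,4-bis(benzyloxy)phenyl]-4,6-bis{[3,4-bis(benzyloxy)benzyl]oxy}-2,3-dihydrobenzofuran-3-carboxylate (trans)
Conditions: NaOMe (0.3 equiv), MeOH/THF, 0 °C → rt
Reagents that add atoms: none
Why: Base-mediated epimerisation at the ester α-carbon should give the thermodynamically favoured 2,3-trans isomer and leave C2 untouched.

Step 6
Reactants: 8 trans ester
Product: 9 [(2S,3R)-2-[3,4-bis(benzyloxy)phenyl]-4,6-bis{[3,4-bis(benzyloxy)benzyl]oxy}-2,3-dihydrobenzofuran-3-yl]methanol (trans)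
Conditions: LiAlH4, THF, 0 °C
Reagents that add atoms: none
Why: Hydride reduction of the ester to the primary alcohol touches no stereocentre and tolerates the benzyl-type ethers.

Step 7
Reactants: 9 trans alcohol
Product: 10 (2S,3S)-2-[3,4-bis(benzyloxy)phenyl]-4,6-bis{[3,4-bis(benzyloxy)benzyl]oxy}-2,3-dihydrobenzofuran-3-carbaldehyde (trans)
Conditions: Dess–Martin periodinane (1.3 equiv), NaHCO3, CH2Cl2, 0 °C; used at once without chromatography
Reagents that add atoms: none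
Why: Dess–Martin oxidation is non-basic, which should avoid loss of the β-aryloxy group and keep the trans aldehyde intact.

Step 8
Reactants: 11 (−)-epicatechin
Product: 12 5,7,3',4'-tetra-O-benzyl-(−)-epicatechin
Conditions: BnBr (4.4 equiv), K2CO3, DMF, 0 °C → rt
Reagents that add atoms: benzyl bromide, BrCc1ccccc1
Why: Williamson benzylation with a carbonate base alkylates the four phenols and leaves the much less acidic 3-OH free.

Step 9
Reactants: 12 5,7,3',4'-tetra-O-benzyl-(−)-epicatechin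
Product: 13 8-bromo-5,7,3',4'-tetra-O-benzyl-(−)-epicatechin
Conditions: NBS (1.0 equiv), CH2Cl2, −78 °C → rt
Reagents that add atoms: N-bromosuccinimide, O=C1CCC(=O)N1Br
Why: Electrophilic aromatic bromination should occur at C8, the most nucleophilic position of ring A.

Step 10
Reactants: 12 5,7,3',4'-tetra-O-benzyl-(−)-epicatechin
Product: 14 8-iodo-5,7,3',4'-tetra-O-benzyl-(−)-epicatechin
Conditions: NIS (1.05 equiv), CH2Cl2, 0 °C
Reagents that add atoms: N-iodosuccinimide, O=C1CCC(=O)N1I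
Why: Electrophilic aromatic iodination should follow the same C8 preference as the bromination.

Step 11
Reactants: 14 8-iodo-5,7,3',4'-tetra-O-benzyl-(−)-epicatechin
Product: 15 4β-(2-ethoxyethoxy)-8-iodo-5,7,3',4'-tetra-O-benzyl-(−)-epicatechin
Conditions: DDQ (2 equiv), 2-ethoxyethanol (5 equiv), CH2Cl2, rt
Reagents that add atoms: 2-ethoxyethanol, CCOCCO
Why: DDQ benzylic oxidation at C4 gives the ring-A-stabilised cation, which the alcohol should trap trans to the 3-OH (4β).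

Step 12
Reactants: 15 4β-(2-ethoxyethoxy)-8-iodo-5,7,3',4'-tetra-O-benzyl-(−)-epicatechin; 13 8-bromo-5,7,3',4'-tetra-O-benzyl-(−)-epicatechin
Product: 16 [8-iodo-5,7,3',4'-tetra-O-benzylepicatechin]-(4β→6)-[8-bromo-5,7,3',4'-tetra-O-benzylepicatechin]
Conditions: 13 (3 equiv), TMSOTf (0.3 equiv), CH2Cl2, −78 → −40 °C; Et3N quench; excess 13 recovered
Reagents that add atoms: none
Why: Lewis-acid Friedel–Crafts interflavan coupling: the C4 cation is attacked anti to the 3-OH (4β) by C6, the only free ring-A position of 13, while the iodine at C8 of 15 and the excess of 13 should suppress self-condensation.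

Step 13
Reactants: 16 iodo bromo dimer
Product: 18 [5,7,3',4'-tetra-O-benzylepicatechin]-(4β→6)-[8-bromo-5,7,3',4'-tetra-O-benzylepicatechin], via arylmagnesium bis-alkoxide 17 (not isolated)
Conditions: iPrMgCl·LiCl (3.5 equiv), THF, −20 → 0 °C; then MeOH, aq. NH4Cl
Reagents that add atoms: none
Why: Halogen–magnesium exchange is much faster for the aryl iodide than for the electron-rich aryl bromide, so protonation should free C8 of the middle unit and keep the bromine on the bottom unit.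

Step 14
Reactants: 10 trans aldehyde; 18 bromo dimer
Product: 22 [5,7-bis-O-{3,4-bis(benzyloxy)benzyl}-3',4'-di-O-benzylepicatechin]-(4β→8)-[5,7,3',4'-tetra-O-benzylepicatechin]-(4β→6)-[8-bromo-5,7,3',4'-tetra-O-benzylepicatechin], via silyloxocarbenium triflate 19 (not isolated), via flavan-4-yl cation 20 (not isolated), via trimethylsilyl ether 21 (not isolated)
Conditions: 18 (2 equiv), TMSOTf (1.3 equiv), 4 Å MS, CH2Cl2 (0.01 M in 10), −78 → −30 °C; aq. NaHCO3; then 1 M HCl/THF, 0 °C; excess 18 recovered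
Reagents that add atoms: none
Why: Proposed new method: TMSOTf silylates the formyl oxygen of 10 to the oxocarbenium ion 19, C2 shifts with retention from C4 to the formyl carbon, and the resulting C4 cation 20, stabilised by O1 and the 5- and 7-oxygens of ring A, is captured by C8 of the middle unit of 18 in a Friedel–Crafts alkylation. The closest known reaction types are the acid-catalysed aldehyde–ketone (retro-pinacol, Wagner–Meerwein) rearrangement with ring expansion and the Lewis-acid coupling of flavan-4-yl cations with flavan-3-ol nucleophiles; their combination on a 2,3-dihydrobenzofuran-3-carbaldehyde has no precedent. Ring C (O1, C2, C3, C4, C4a, C8a) is closed by a 1,2-shift, that is by expansion of the five-membered ring O1–C2–C4–C4a–C8a, the former formyl carbon entering as C3 between C2 and C4. C2 keeps the configuration set in step 4; C3 is set by the reacting rotamer, in which the silylated oxygen points away from the 5-alkoxy group of ring A and the C4–C2 bond lies parallel to the carbonyl π* orbital, which in the trans aldehyde places the oxygen cis to the ring B aryl group (2,3-cis); C4 is set by attack anti to the pseudo-axial 3-OTMS group (4β). The step needs the shift to outrun both direct attack of 18 on the formyl carbon and a 1,2-hydride shift from C4 (helped by high dilution, the intramolecular nature of the shift and the poor alignment of the C4–H bond in the reactive rotamer), and it needs C8 of the middle unit to be the only reactive arene position (secured by the bromine at C8 of the bottom unit and the lower reactivity of C6). The acidic work-up cleaves the silyl ether 21 to 22.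

Step 15
Reactants: 22 protected bromo trimer
Product: 23 epicatechin-(4β→8)-epicatechin-(4β→6)-epicatechin (CNP0178679.3)
Conditions: H2 (1 atm), Pd(OH)2/C, NaHCO3 (1.1 equiv), THF/MeOH/H2O, rt; Sephadex LH-20
Reagents that add atoms: none
Why: Catalytic hydrogenolysis should cleave all fourteen benzyl ethers and both 3,4-dioxygenated benzyl ethers and reduce the C–Br bond, while the buffer protects the acid-labile interflavan bonds and no stereocentre is touched.

**Compound list**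

1 | phloroglucinol triacetate | CC(=O)Oc1cc(OC(C)=O)cc(OC(C)=O)c1 | starting material
2 | 3,4-bis(benzyloxy)benzyl chloride | ClCc1ccc(OCc2ccccc2)c(OCc2ccccc2)c1 | starting material
3 | 1,3,5-tris{[3,4-bis(benzyloxy)benzyl]oxy}benzene | c1(OCc3ccc(OCc4ccccc4)c(OCc4ccccc4)c3)cc(OCc3ccc(OCc4ccccc4)c(OCc4ccccc4)c3)cc(OCc3ccc(OCc4ccccc4)c(OCc4ccccc4)c3)c1 | intermediate
4 | methyl 2-oxo-2-(2,4,6-tris{[3,4-bis(benzyloxy)benzyl]oxy}phenyl)acetate | COC(=O)C(=O)c1c(OCc3ccc(OCc4ccccc4)c(OCc4ccccc4)c3)cc(OCc3ccc(OCc4ccccc4)c(OCc4ccccc4)c3)cc1OCc3ccc(OCc4ccccc4)c(OCc4ccccc4)c3 | intermediate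
5 | tosylhydrazone of 4 | COC(=O)C(=NNS(=O)(=O)c1ccc(C)cc1)c1c(OCc3ccc(OCc4ccccc4)c(OCc4ccccc4)c3)cc(OCc3ccc(OCc4ccccc4)c(OCc4ccccc4)c3)cc1OCc3ccc(OCc4ccccc4)c(OCc4ccccc4)c3 | intermediate
6 | methyl 2-diazo-2-(2,4,6-tris{[3,4-bis(benzyloxy)benzyl]oxy}phenyl)acetate | COC(=O)C(=[N+]=[N-])c1c(OCc3ccc(OCc4ccccc4)c(OCc4ccccc4)c3)cc(OCc3ccc(OCc4ccccc4)c(OCc4ccccc4)c3)cc1OCc3ccc(OCc4ccccc4)c(OCc4ccccc4)c3 | intermediate
7 | methyl (2S,3R)-2-[3,4-bis(benzyloxy)phenyl]-4,6-bis{[3,4-bis(benzyloxy)benzyl]oxy}-2,3-dihydrobenzofuran-3-carboxylate (cis) | c1(OCc3ccc(OCc4ccccc4)c(OCc4ccccc4)c3)cc(OCc3ccc(OCc4ccccc4)c(OCc4ccccc4)c3)c2c(c1)O[C@H](c1ccc(OCc3ccccc3)c(OCc3ccccc3)c1)[C@@H]2C(=O)OC | intermediate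
8 | methyl (2S,3S)-2-[3,4-bis(benzyloxy)phenyl]-4,6-bis{[3,4-bis(benzyloxy)benzyl]oxy}-2,3-dihydrobenzofuran-3-carboxylate (trans) | c1(OCc3ccc(OCc4ccccc4)c(OCc4ccccc4)c3)cc(OCc3ccc(OCc4ccccc4)c(OCc4ccccc4)c3)c2c(c1)O[C@H](c1ccc(OCc3ccccc3)c(OCc3ccccc3)c1)[C@H]2C(=O)OC | intermediate
9 | [(2S,3R)-2-[3,4-bis(benzyloxy)phenyl]-4,6-bis{[3,4-bis(benzyloxy)benzyl]oxy}-2,3-dihydrobenzofuran-3-yl]methanol (trans) | c1(OCc3ccc(OCc4ccccc4)c(OCc4ccccc4)c3)cc(OCc3ccc(OCc4ccccc4)c(OCc4ccccc4)c3)c2c(c1)O[C@H](c1ccc(OCc3ccccc3)c(OCc3ccccc3)c1)[C@H]2CO | intermediate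
10 | (2S,3S)-2-[3,4-bis(benzyloxy)phenyl]-4,6-bis{[3,4-bis(benzyloxy)benzyl]oxy}-2,3-dihydrobenzofuran-3-carbaldehyde (trans) | c1(OCc3ccc(OCc4ccccc4)c(OCc4ccccc4)c3)cc(OCc3ccc(OCc4ccccc4)c(OCc4ccccc4)c3)c2c(c1)O[C@H](c1ccc(OCc3ccccc3)c(OCc3ccccc3)c1)[C@H]2C=O | intermediate
11 | (−)-epicatechin | Oc1cc(O)c2c(c1)O[C@H](c1ccc(O)c(O)c1)[C@H](O)C2 | starting material
12 | 5,7,3',4'-tetra-O-benzyl-(−)-epicatechin | O(Cc1ccccc1)c1cc(OCc3ccccc3)c2c(c1)O[C@H](c1ccc(OCc3ccccc3)c(OCc3ccccc3)c1)[C@H](O)C2 | intermediate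
13 | 8-bromo-5,7,3',4'-tetra-O-benzyl-(−)-epicatechin | O(Cc1ccccc1)c1cc(OCc3ccccc3)c2c(c1Br)O[C@H](c1ccc(OCc3ccccc3)c(OCc3ccccc3)c1)[C@H](O)C2 | intermediate
14 | 8-iodo-5,7,3',4'-tetra-O-benzyl-(−)-epicatechin | O(Cc1ccccc1)c1cc(OCc3ccccc3)c2c(c1I)O[C@H](c1ccc(OCc3ccccc3)c(OCc3ccccc3)c1)[C@H](O)C2 | intermediate
15 | 4β-(2-ethoxyethoxy)-8-iodo-5,7,3',4'-tetra-O-benzyl-(−)-epicatechin | O(Cc1ccccc1)c1cc(OCc3ccccc3)c2c(c1I)O[C@H](c1ccc(OCc3ccccc3)c(OCc3ccccc3)c1)[C@H](O)[C@H]2OCCOCC | intermediate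
16 | [8-iodo-5,7,3',4'-tetra-O-benzylepicatechin]-(4β→6)-[8-bromo-5,7,3',4'-tetra-O-benzylepicatechin] | O(Cc1ccccc1)c1cc(OCc3ccccc3)c2c(c1I)O[C@H](c1ccc(OCc3ccccc3)c(OCc3ccccc3)c1)[C@H](O)[C@H]2c1c(OCc3ccccc3)c(Br)c2c(c1OCc3ccccc3)C[C@@H](O)[C@@H](c1ccc(OCc3ccccc3)c(OCc3ccccc3)c1)O2 | intermediate
17 | C8 arylmagnesium chloride bis(chloromagnesium alkoxide) of the dimer | O(Cc1ccccc1)c1cc(OCc3ccccc3)c2c(c1[Mg]Cl)O[C@H](c1ccc(OCc3ccccc3)c(OCc3ccccc3)c1)[C@H](O[Mg]Cl)[C@H]2c1c(OCc3ccccc3)c(Br)c2c(c1OCc3ccccc3)C[C@@H](O[Mg]Cl)[C@@H](c1ccc(OCc3ccccc3)c(OCc3ccccc3)c1)O2 | intermediate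
18 | [5,7,3',4'-tetra-O-benzylepicatechin]-(4β→6)-[8-bromo-5,7,3',4'-tetra-O-benzylepicatechin] | O(Cc1ccccc1)c1cc(OCc3ccccc3)c2c(c1)O[C@H](c1ccc(OCc3ccccc3)c(OCc3ccccc3)c1)[C@H](O)[C@H]2c1c(OCc3ccccc3)c(Br)c2c(c1OCc3ccccc3)C[C@@H](O)[C@@H](c1ccc(OCc3ccccc3)c(OCc3ccccc3)c1)O2 | intermediate
19 | O-trimethylsilyl oxocarbenium triflate of 10 | c1(OCc3ccc(OCc4ccccc4)c(OCc4ccccc4)c3)cc(OCc3ccc(OCc4ccccc4)c(OCc4ccccc4)c3)c2c(c1)O[C@H](c1ccc(OCc3ccccc3)c(OCc3ccccc3)c1)[C@H]2C=[O+][Si](C)(C)C.[O-]S(=O)(=O)C(F)(F)F | intermediate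
20 | (2R,3R)-3-trimethylsilyloxy-flavan-4-yl cation triflate (ring-expanded) | c1(OCc3ccc(OCc4ccccc4)c(OCc4ccccc4)c3)cc(OCc3ccc(OCc4ccccc4)c(OCc4ccccc4)c3)c2c(c1)O[C@H](c1ccc(OCc3ccccc3)c(OCc3ccccc3)c1)[C@H](O[Si](C)(C)C)[CH+]2.[O-]S(=O)(=O)C(F)(F)F | intermediate
21 | top-unit 3-O-trimethylsilyl ether of 22 | c1(OCc3ccc(OCc4ccccc4)c(OCc4ccccc4)c3)cc(OCc3ccc(OCc4ccccc4)c(OCc4ccccc4)c3)c2c(c1)O[C@H](c1ccc(OCc3ccccc3)c(OCc3ccccc3)c1)[C@H](O[Si](C)(C)C)[C@H]2c1c(OCc3ccccc3)cc(OCc3ccccc3)c2c1O[C@H](c1ccc(OCc3ccccc3)c(OCc3ccccc3)c1)[C@H](O)[C@H]2c1c(OCc3ccccc3)c(Br)c2c(c1OCc3ccccc3)C[C@@H](O)[C@@H](c1ccc(OCc3ccccc3)c(OCc3ccccc3)c1)O2 | intermediate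
22 | [5,7-bis-O-{3,4-bis(benzyloxy)benzyl}-3',4'-di-O-benzylepicatechin]-(4β→8)-[5,7,3',4'-tetra-O-benzylepicatechin]-(4β→6)-[8-bromo-5,7,3',4'-tetra-O-benzylepicatechin] | c1(OCc3ccc(OCc4ccccc4)c(OCc4ccccc4)c3)cc(OCc3ccc(OCc4ccccc4)c(OCc4ccccc4)c3)c2c(c1)O[C@H](c1ccc(OCc3ccccc3)c(OCc3ccccc3)c1)[C@H](O)[C@H]2c1c(OCc3ccccc3)cc(OCc3ccccc3)c2c1O[C@H](c1ccc(OCc3ccccc3)c(OCc3ccccc3)c1)[C@H](O)[C@H]2c1c(OCc3ccccc3)c(Br)c2c(c1OCc3ccccc3)C[C@@H](O)[C@@H](c1ccc(OCc3ccccc3)c(OCc3ccccc3)c1)O2 | intermediate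
23 | epicatechin-(4β→8)-epicatechin-(4β→6)-epicatechin (CNP0178679.3) | Oc1cc(O)c2c(c1)O[C@H](c1ccc(O)c(O)c1)[C@H](O)[C@H]2c1c(O)cc(O)c2c1O[C@H](c1ccc(O)c(O)c1)[C@H](O)[C@H]2c1c(O)cc2c(c1O)C[C@@H](O)[C@@H](c1ccc(O)c(O)c1)O2 | target

**Count and risks**

Total step count: 15. Longest linear sequence: 9 steps (steps 1–7, 14, 15).

Steps most likely to fail:

1. Step 14 (Proposed new method). The nucleophile may attack the activated formyl carbon directly before the shift. A 1,2-hydride shift from C4 followed by proton loss from C2 may aromatise the furan ring. The shift may take place through the other rotamer and give the 2,3-trans series, or the C2–O1 bond may ionise and erode C2. The Lewis acid may also ionise the 3,4-dialkoxybenzyl ethers at the 5- and 7-oxygens. Fallback with known chemistry, setting out from 12 and 18 and coming back at 23: DDQ oxidation of 12 in the presence of 2-ethoxyethanol should give 4β-(2-ethoxyethoxy)-5,7,3',4'-tetra-O-benzyl-(−)-epicatechin F1. TMSOTf-mediated coupling of F1 with an excess of 18 should give the all-benzyl protected bromo trimer F2, which the hydrogenolysis of step 15 converts into 23. The top unit then comes from the chiral pool and its ring C is not built.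

2. Step 4. The two ortho substituents twist the aryl group out of conjugation with the carbene, which may lower the enantioselectivity; oxonium ylide formation with benzyl shift may compete with C–H insertion. Fallback by auxiliary control instead of catalyst control, setting out from 4 and coming back at 9: Ti(OiPr)4-mediated transesterification of 4 with (S)-2-hydroxy-1-(pyrrolidin-1-yl)propan-1-one should give the lactamide ketoester F3. The tosylhydrazide and DBU sequence of step 3 should lead through the tosylhydrazone F4 to the diazoester F5. Insertion with the matched Rh2(DOSP)4 enantiomer should give the trans dihydrobenzofuran lactamide ester F6 diastereoselectively, which can be purified as a single diastereomer. LiAlH4 reduction of F6 returns to 9.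

3. Step 2. The Lewis acid may cleave the electron-rich benzyl ethers (chelation-assisted ortho-dealkylation once the ketone is in place). Fallback without an acid chloride or a strong Lewis acid, setting out from 3 and coming back at 4: hydroxyalkylation of 3 with an excess of methyl glyoxylate under Yb(OTf)3 catalysis should give the racemic mandelate methyl 2-hydroxy-2-(2,4,6-tris{[3,4-bis(benzyloxy)benzyl]oxy}phenyl)acetate F7, and Dess–Martin oxidation of F7 returns to 4.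

Further compounds

F1 | step 14 | 4β-(2-ethoxyethoxy)-5,7,3',4'-tetra-O-benzyl-(−)-epicatechin | O(Cc1ccccc1)c1cc(OCc3ccccc3)c2c(c1)O[C@H](c1ccc(OCc3ccccc3)c(OCc3ccccc3)c1)[C@H](O)[C@H]2OCCOCC
F2 | step 14 | [5,7,3',4'-tetra-O-benzylepicatechin]-(4β→8)-[5,7,3',4'-tetra-O-benzylepicatechin]-(4β→6)-[8-bromo-5,7,3',4'-tetra-O-benzylepicatechin] | O(Cc1ccccc1)c1cc(OCc3ccccc3)c2c(c1)O[C@H](c1ccc(OCc3ccccc3)c(OCc3ccccc3)c1)[C@H](O)[C@H]2c1c(OCc3ccccc3)cc(OCc3ccccc3)c2c1O[C@H](c1ccc(OCc3ccccc3)c(OCc3ccccc3)c1)[C@H](O)[C@H]2c1c(OCc3ccccc3)c(Br)c2c(c1OCc3ccccc3)C[C@@H](O)[C@@H](c1ccc(OCc3ccccc3)c(OCc3ccccc3)c1)O2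
F3 | step 4 | (S)-1-oxo-1-(pyrrolidin-1-yl)propan-2-yl 2-oxo-2-(2,4,6-tris{[3,4-bis(benzyloxy)benzyl]oxy}phenyl)acetate | C[C@H](OC(=O)C(=O)c1c(OCc3ccc(OCc4ccccc4)c(OCc4ccccc4)c3)cc(OCc3ccc(OCc4ccccc4)c(OCc4ccccc4)c3)cc1OCc3ccc(OCc4ccccc4)c(OCc4ccccc4)c3)C(=O)N1CCCC1
F4 | step 4 | tosylhydrazone of F3 | C[C@H](OC(=O)C(=NNS(=O)(=O)c1ccc(C)cc1)c1c(OCc3ccc(OCc4ccccc4)c(OCc4ccccc4)c3)cc(OCc3ccc(OCc4ccccc4)c(OCc4ccccc4)c3)cc1OCc3ccc(OCc4ccccc4)c(OCc4ccccc4)c3)C(=O)N1CCCC1
F5 | step 4 | (S)-1-oxo-1-(pyrrolidin-1-yl)propan-2-yl 2-diazo-2-(2,4,6-tris{[3,4-bis(benzyloxy)benzyl]oxy}phenyl)acetate | C[C@H](OC(=O)C(=[N+]=[N-])c1c(OCc3ccc(OCc4ccccc4)c(OCc4ccccc4)c3)cc(OCc3ccc(OCc4ccccc4)c(OCc4ccccc4)c3)cc1OCc3ccc(OCc4ccccc4)c(OCc4ccccc4)c3)C(=O)N1CCCC1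
F6 | step 4 | (S)-1-oxo-1-(pyrrolidin-1-yl)propan-2-yl (2S,3S)-2-[3,4-bis(benzyloxy)phenyl]-4,6-bis{[3,4-bis(benzyloxy)benzyl]oxy}-2,3-dihydrobenzofuran-3-carboxylate (trans) | c1(OCc3ccc(OCc4ccccc4)c(OCc4ccccc4)c3)cc(OCc3ccc(OCc4ccccc4)c(OCc4ccccc4)c3)c2c(c1)O[C@H](c1ccc(OCc3ccccc3)c(OCc3ccccc3)c1)[C@H]2C(=O)O[C@@H](C)C(=O)N1CCCC1
F7 | step 2 | methyl 2-hydroxy-2-(2,4,6-tris{[3,4-bis(benzyloxy)benzyl]oxy}phenyl)acetate (racemic) | COC(=O)C(O)c1c(OCc3ccc(OCc4ccccc4)c(OCc4ccccc4)c3)cc(OCc3ccc(OCc4ccccc4)c(OCc4ccccc4)c3)cc1OCc3ccc(OCc4ccccc4)c(OCc4ccccc4)c3
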